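## The problem

The target (CNP0400752.1) is a single eleven-membered carbocycle with no ring fusion to lean on. The ring is numbered here from C1, the ring carbon that carries the exocyclic CH2, through C2 and C3, the C4=C5 alkene (carboxyl on C5, C3 and C6 cis, E by the sequence rule), C6, C7 (isovalerate, S), C8, the quaternary C9, C10 and C11 (free allylic carbinol, S). In the systematic names below, ring positions 1, 2, 5, 6, 8 and 10 are C5, C4, C1, C11, C9 and C7.

The two stereocentres stand 1,5 to each other across C9. Neither can be expected to steer the other in an open chain, so C7 needs an outside source of chirality and C11 must come from the ring as it closes or from a reagent. C7 is awkward in its own right: it lies between two methylene groups of similar size (C6 and C8), so a C7 ketone gives a chiral reductant little to tell apart.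

Three features limit what may be done late:
- the allylic C11 carbinol beside the 1,1-disubstituted alkene is open to ionisation and alkene migration in strong acid;
- the free acid sits beside an ester that must stay, which excludes a closing saponification;
- a free C7 hydroxyl is γ to the C5 carboxyl and would close to an α-alkylidene butyrolactone if the carboxyl were at all activated.

The ring is of medium size, so its closure should be left to a reaction that has been shown to form macrocycles of this kind and that ends on sp2 carbon.

The feature that opens the synthesis is the sequence C8–C7(O)–C6–C5(sp2). This is an alkyl–CH(X)–CH2–alkenyl pattern, which is what results when an alkyl group and an alkenyl group are added across a vinylboron unit, with boron later exchanged for oxygen with retention.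

## Retrosynthesis

**Unmasking.** Target 21 is traced to macrocycle 19, its tert-butyl ester and C11 triethylsilyl ether; only C–O and Si–O bonds are cut. The tert-butyl ester is chosen because it resists the boron ate complex, fluoride and nickel, and because its bulk prevents lactonisation of a free C7 hydroxyl. It is removed with a silyl triflate through silyl ester 20, not with strong protic acid, so the allylic C11–O bond is not ionised.

**Ring closure.** 19 is cut at C1–C11 to give ynal 18. Cuts at C2–C3 or C10–C11 would demand sp3–sp3 macrocyclisation, and metathesis at C4=C5 would have to build a trisubstituted enoate in the presence of a second 1,1-disubstituted alkene. The C1–C11 cut turns the exocyclic alkene and the carbinol into a terminal alkyne and an aldehyde, both trivial to carry. The forward reaction must bond the internal alkyne carbon (exocyclic mode, eleven- not twelve-membered ring) and choose the face of the aldehyde.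

**Functional group adjustment.** 18 comes from alcohol 17 by oxidation, 17 from the doubly silylated 16 by fluoride, 16 from alcohol 14 and isovaleryl chloride 15, and 14 from boronate 13 by oxidation with retention. No skeletal bond is cut. The isovalerate is put on directly after the oxidation so that the γ-hydroxy ester is never stored.

**Key disconnection.** 13 is cut at C7–C8 and C5–C6 into three pieces: iodide 4 (used as alkyllithium 11), vinylboronic ester 10 and bromo enoate 9, joined through ate complex 12. An aldol or allylation route to the C7 carbinol leads to the lactone or to the branched regioisomer, and reduction of a C7 ketone lacks steric bias. This cut sets C7 by a catalyst during C–C bond formation and takes the alkene geometry from the bromide. The precursors are an achiral C4 iodide, a commercial C2 unit and an achiral C7 bromo enoate. The forward reaction must be enantioselective, stereoretentive at C5 and tolerant of ester and silylalkyne.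

**Bromo enoate.** 9 is cut at C4=C5 into aldehyde 6 and ylide 7 (brominated in the flask to 8). A stabilised ylide places the ester trans to the chain, which is the needed geometry. 6 is the oxidation product of the commercial silylpentynol 5.

**Iodide.** 4 comes from alcohol 3 by substitution, 3 from diol 2 by silylation of the unhindered hydroxyl, and 2 from 2,2-dimethylsuccinic acid 1 by reduction. The neopentyl position, the hard one to functionalise, is kept for the iodide, which then cannot β-eliminate.

## Roads not taken

**Alternative 1:** Eschenmoser–Tanabe fragmentation to cycloundecynone A1.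
- Cut: read backwards, a C5–C11 bond is added, hiding the eleven-membered ring in the six–seven fused epoxy ketone A2 (C4 ketone, C5–C11 epoxide).
- Forward key step: tosylhydrazide condenses at the C4 ketone of A2 and fragmentation with loss of N2 and sulfinate breaks C5–C11, giving A1 with a C4–C5 triple bond and a C11 ketone.
- Merits: the medium ring comes from two common rings by a unimolecular step at ordinary concentration. Syn addition to the ring alkyne would give the cis ring alkene for free. The C11 ketone invites reagent-controlled reduction.
- Weak points: A1 lacks the carboxyl, the methylene and the C11 hydrogen. The carboxyl must be delivered to C5 and not C4 of an alkyne whose two ends both carry CH2 groups, and only the remote C7 oxygen could direct it. A2 needs a tetrasubstituted enone at a ring fusion and an enantioselective entry to C7 inside a seven-membered ring.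
- Comparison: this road is the safer one for ring formation. Against it, the chosen plan has carboxyl position, alkene geometry and C7 all fixed in 13 after one step, and its ring closure creates the C1 methylene and C11 oxygen directly.

**Alternative 2:** electroreductive decarboxylative radical macrocyclisation to the protected target A3.
- Cut: C3–C4.
- Forward key step: cathodic reduction of the open-chain N-hydroxyphthalimide ester A4 releases CO2 and a primary C3 radical. This adds 11-endo to C4 of the β-phenylsulfonyl enoate and expels the sulfonyl radical, giving A3.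
- Merits: the closure forms no stereocentre, so C11 could be set beforehand in the open chain by a reagent. This is a real advantage over the chosen plan, where C11 is born in the ring closure. A3 is one deprotection from the target.
- Weak points: an unstabilised primary radical must find the acceptor across eleven atoms before it is reduced further or abstracts hydrogen. The C4=C5 geometry is decided in the β-scission after free rotation at the C5 radical, so it is not tied to the precursor. A4 must carry every functional group and both stereocentres along one long linear sequence.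
- Comparison: the chosen plan cannot match the stereochemically silent ring closure. It sets against it a stereoretentive origin of the alkene geometry, three short fragments, and a macrocyclisation class with a record for exocyclic allylic alcohols.

**Alternative 3:** anionic oxy-Cope ring expansion to keto enoate A5.
- Cut: read backwards, C2–C3 is broken and C5–C11 formed, giving the cis-1,2-divinylcycloheptanol A6.
- Forward key step: deprotonation of A6 with KH and 18-crown-6 triggers the [3,3] shift, which forms C2–C3, breaks C5–C11 and gives A5 as its C1–C11 enolate.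
- Merits: a four-carbon ring expansion without high dilution. The enolate is regiodefined towards C1, so the methylene could be introduced in the same flask.
- Weak points: A6 is a β-hydroxy ester with a quaternary α-carbon, and its alkoxide can cleave by retro-aldol along the very C5–C11 bond instead of rearranging. The cis-divinyl arrangement forces a boat-like transition state, so the C4=C5 geometry is not assured. Two contiguous fully substituted carbons must be built with the vinyl groups cis. A5 still needs C11 reduction and exchange of the C7 protecting group.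
- Comparison: this road is better at ring formation and at placing the methylene. The chosen plan avoids the retro-aldol-prone alkoxide and the congested precursor, and fixes geometry and C7 by catalyst and substrate design.

Key step: step 6

Remarks on the chemistry (assumptions):
- 5-(Trimethylsilyl)pent-4-yn-1-ol 5 is taken as commercial; otherwise it is one C-silylation from pent-4-yn-1-ol.
- Which antipode of MandyPhos gives the 7S boronate is to be settled on the first run by MTPA ester analysis of 14; both antipodes are available, so the route does not depend on the answer.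
- Step 11 is taken to give the 11S epimer as the major, separable product; this rests on substrate control, and a reagent-controlled correction is given among the uncertain steps.

## Route

Step 1
Reactants: 1 2,2-dimethylsuccinic acid
Product: 2 2,2-dimethylbutane-1,4-diol
Conditions: LiAlH4, THF, 0 °C → reflux; aqueous NaOH work-up
Reagents that add atoms: none
Why: Exhaustive hydride reduction of both carboxyl groups (LiAlH4 reduction of a dicarboxylic acid); no stereocentre and no other functional group is present.

Step 2
Reactants: 2 2,2-dimethylbutane-1,4-diol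
Product: 3 4-(tert-butyldimethylsilyloxy)-2,2-dimethylbutan-1-ol
Conditions: TBSCl (1.0 equiv), imidazole, CH2Cl2, −20 → 0 °C
Reagents that add atoms: tert-butyldimethylsilyl chloride, CC(C)(C)[Si](C)(C)Cl
Why: Selective monosilylation: the C4 hydroxyl is an unhindered primary alcohol and the C1 hydroxyl is neopentyl, so one equivalent of the bulky silyl chloride at low temperature should take only the former.

Step 3
Reactants: 3 4-(tert-butyldimethylsilyloxy)-2,2-dimethylbutan-1-ol
Product: 4 tert-butyl(4-iodo-3,3-dimethylbutoxy)dimethylsilane
Conditions: I2, PPh3, imidazole, toluene, 80 °C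
Reagents that add atoms: iodine, II
Why: Appel-type iodination through the alkoxyphosphonium iodide; displacement at the neopentyl carbon is slow, hence the heating, and imidazole keeps the medium neutral for the silyl ether.

Step 4
Reactants: 5 5-(trimethylsilyl)pent-4-yn-1-ol
Product: 6 5-(trimethylsilyl)pent-4-ynal
Conditions: Dess–Martin periodinane, CH2Cl2, 0 °C → rt
Reagents that add atoms: none
Why: Dess–Martin oxidation of a primary alcohol stops at the aldehyde; the C-silyl alkyne is inert.

Step 5
Reactants: 6 5-(trimethylsilyl)pent-4-ynal, 7 tert-butyl 2-(triphenyl-λ5-phosphanylidene)acetate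
Product: 9 tert-butyl (Z)-2-bromo-7-(trimethylsilyl)hept-2-en-6-ynoate, via bromo ylide 8 (not isolated)
Conditions: 7, NBS (1.0 equiv), CH2Cl2, −20 °C; then 6, −20 °C → rt
Reagents that add atoms: N-bromosuccinimide, O=C1CCC(=O)N1Br
Why: Halogenation of the stabilised ylide gives bromo ylide 8 (the succinimide anion is the base), and its Wittig reaction places the ester trans to the aldehyde chain as stabilised ylides do, which is the Z bromide. No excess of NBS is used, so the silylalkyne is not exposed to electrophilic bromine; the minor E isomer is removed by chromatography.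

Step 6
Reactants: 4 tert-butyl(4-iodo-3,3-dimethylbutoxy)dimethylsilane, 10 vinylboronic acid pinacol ester, 9 tert-butyl (Z)-2-bromo-7-(trimethylsilyl)hept-2-en-6-ynoate
Product: 13 tert-butyl (2E)-2-[(2S)-6-(tert-butyldimethylsilyloxy)-4,4-dimethyl-2-(4,4,5,5-tetramethyl-1,3,2-dioxaborolan-2-yl)hexyl]-7-(trimethylsilyl)hept-2-en-6-ynoate, via alkyllithium 11 (not isolated), via boron ate complex 12 (not isolated)
Conditions: 4, t-BuLi (2.0 equiv), Et2O/pentane, −78 °C; then 10, −78 °C → rt; solvent exchange to THF; then 9, Pd(OAc)2 (2 mol %), MandyPhos (2.4 mol %), KOTf (3 equiv), 60 °C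
Reagents that add atoms: none
Why: This is the Pd-catalysed enantioselective conjunctive cross-coupling of a vinylboron ate complex with a C(sp2) halide, a known reaction type that proceeds by a metal-induced 1,2-metallate shift. Lithium–iodine exchange on 4 gives 11, which cannot β-eliminate because C9 is quaternary, and 11 adds to boron of 10 to give the four-coordinate complex 12. Zerovalent palladium inserts into the C5–Br bond of 9 with retention, and KOTf removes bromide and the iodide left from the exchange as potassium salts, which frees a site on the cationic alkenylpalladium for the vinyl group of 12. C8 then migrates from boron to C7 anti to palladium while C6 becomes bonded to palladium, and reductive elimination joins C6 to C5, so C7–C8 and C5–C6 are formed and no ring is closed. C7 is the only new stereocentre and is set by the chiral bisphosphine on palladium, which selects the face of the vinyl group (catalyst control; neither partner carries a stereocentre). The C4=C5 geometry is that of the bromide (C3 and C6 cis; the descriptor changes from Z to E only because carbon replaces bromine). The step needs conjunctive coupling to outrun direct Suzuki-type transfer and β-hydride elimination from the C6–Pd intermediate, which the wide-bite-angle ferrocenyl bisphosphine secures, and it needs the ate complex to ignore the ester and the alkyne, which the tert-butyl and trimethylsilyl groups secure.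

Step 7
Reactants: 13 tert-butyl (2E)-2-[(2S)-6-(tert-butyldimethylsilyloxy)-4,4-dimethyl-2-(4,4,5,5-tetramethyl-1,3,2-dioxaborolan-2-yl)hexyl]-7-(trimethylsilyl)hept-2-en-6-ynoate
Product: 14 tert-butyl (2E)-2-[(2S)-6-(tert-butyldimethylsilyloxy)-2-hydroxy-4,4-dimethylhexyl]-7-(trimethylsilyl)hept-2-en-6-ynoate
Conditions: NaBO3·4H2O, THF/H2O, rt
Reagents that add atoms: sodium perborate tetrahydrate, O.O.O.O.[Na+].[O-]OB=O
Why: Perborate oxidation of a secondary pinacol boronate; C7 shifts from boron to oxygen with retention, so the 7S boronate gives the 7S alcohol. The mild, weakly basic oxidant spares the enoate, and the bulk of the tert-butyl ester keeps the γ-hydroxy ester from lactonising.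

Step 8
Reactants: 14 tert-butyl (2E)-2-[(2S)-6-(tert-butyldimethylsilyloxy)-2-hydroxy-4,4-dimethylhexyl]-7-(trimethylsilyl)hept-2-en-6-ynoate, 15 3-methylbutanoyl chloride
Product: 16 tert-butyl (2E)-2-[(2S)-6-(tert-butyldimethylsilyloxy)-4,4-dimethyl-2-(3-methylbutanoyloxy)hexyl]-7-(trimethylsilyl)hept-2-en-6-ynoate
Conditions: pyridine, DMAP (cat.), CH2Cl2, 0 °C → rt
Reagents that add atoms: none
Why: DMAP-catalysed acylation of the secondary alcohol with the acid chloride; it does not touch the stereocentre and removes the lactonisation risk at once.

Step 9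
Reactants: 16 tert-butyl (2E)-2-[(2S)-6-(tert-butyldimethylsilyloxy)-4,4-dimethyl-2-(3-methylbutanoyloxy)hexyl]-7-(trimethylsilyl)hept-2-en-6-ynoate
Product: 17 tert-butyl (2E)-2-[(2S)-6-hydroxy-4,4-dimethyl-2-(3-methylbutanoyloxy)hexyl]hept-2-en-6-ynoate
Conditions: TBAF, AcOH, THF, 0 °C → rt
Reagents that add atoms: none
Why: Fluoride cleaves the primary silyl ether and the alkynyl C–Si bond in one operation. Acetic acid buffers the alkoxide, and the two oxygens are 1,5-related, so the isovalerate should neither migrate nor be lost.

Step 10
Reactants: 17 tert-butyl (2E)-2-[(2S)-6-hydroxy-4,4-dimethyl-2-(3-methylbutanoyloxy)hexyl]hept-2-en-6-ynoate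
Product: 18 tert-butyl (2E)-2-[(2S)-4,4-dimethyl-2-(3-methylbutanoyloxy)-6-oxohexyl]hept-2-en-6-ynoate
Conditions: Dess–Martin periodinane, CH2Cl2, 0 °C → rt
Reagents that add atoms: none
Why: Dess–Martin oxidation to the aldehyde; the terminal alkyne and both esters are inert, and the aldehyde has no stereocentre at its α-carbon to lose.

Step 11
Reactants: 18 tert-butyl (2E)-2-[(2S)-4,4-dimethyl-2-(3-methylbutanoyloxy)-6-oxohexyl]hept-2-en-6-ynoate
Product: 19 tert-butyl (1E,6S,10S)-8,8-dimethyl-5-methylidene-10-(3-methylbutanoyloxy)-6-(triethylsilyloxy)cycloundec-1-ene-1-carboxylate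
Conditions: Ni(cod)2 (20 mol %), DP-IPr·HCl [1,3-bis(2,6-diisopropylphenyl)-4,5-diphenylimidazolinium chloride] (20 mol %), KOt-Bu (20 mol %), Et3SiH (5 equiv), THF, rt, slow addition of 18 (final 0.005 M)
Reagents that add atoms: triethylsilane, CC[SiH](CC)CC
Why: Ni-catalysed reductive ynal macrocyclisation: zerovalent nickel couples alkyne and aldehyde oxidatively to an oxanickelacycle, and σ-bond metathesis with the silane followed by C–H reductive elimination releases the silyl ether. The bulky carbene directs C–C bond formation to the internal alkyne carbon C1, which gives the exocyclic methylene and the eleven- rather than twelve-membered ring. C11 is created here under control of the forming ring (C7 substituent, C9 gem-dimethyl group, cis ring alkene); the 11S epimer is carried on, and slow addition holds back oligomerisation.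

Step 12
Reactants: 19 tert-butyl (1E,6S,10S)-8,8-dimethyl-5-methylidene-10-(3-methylbutanoyloxy)-6-(triethylsilyloxy)cycloundec-1-ene-1-carboxylate
Product: 21 (1E,6S,10S)-6-hydroxy-8,8-dimethyl-5-methylidene-10-(3-methylbutanoyloxy)cycloundec-1-ene-1-carboxylic acid, via trimethylsilyl ester 20 (not isolated)
Conditions: TMSOTf, 2,6-lutidine, CH2Cl2, 0 °C; then 1 M aq HCl, THF, 0 °C
Reagents that add atoms: none
Why: Silyl triflate-mediated cleavage of the tert-butyl ester (O-silylation, loss of isobutene) runs under buffered, non-protic conditions that should not ionise the allylic C11–O bond. Brief dilute acid then hydrolyses the silyl ester and the triethylsilyl ether; the stereocentres and the isovalerate are not involved.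

## Compound list

1 | 2,2-dimethylsuccinic acid | CC(C)(CC(=O)O)C(=O)O | starting material
2 | 2,2-dimethylbutane-1,4-diol | OCCC(C)(C)CO | intermediate
3 | 4-(tert-butyldimethylsilyloxy)-2,2-dimethylbutan-1-ol | CC(C)(C)[Si](C)(C)OCCC(C)(C)CO | intermediate
4 | tert-butyl(4-iodo-3,3-dimethylbutoxy)dimethylsilane | CC(C)(C)[Si](C)(C)OCCC(C)(C)CI | intermediate
5 | 5-(trimethylsilyl)pent-4-yn-1-ol | C[Si](C)(C)C#CCCCO | starting material
6 | 5-(trimethylsilyl)pent-4-ynal | C[Si](C)(C)C#CCCC=O | intermediate
7 | tert-butyl 2-(triphenyl-λ5-phosphanylidene)acetate | CC(C)(C)OC(=O)C=P(c1ccccc1)(c1ccccc1)c1ccccc1 | starting material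
8 | tert-butyl 2-bromo-2-(triphenyl-λ5-phosphanylidene)acetate | CC(C)(C)OC(=O)C(Br)=P(c1ccccc1)(c1ccccc1)c1ccccc1 | intermediate
9 | tert-butyl (Z)-2-bromo-7-(trimethylsilyl)hept-2-en-6-ynoate | C[Si](C)(C)C#CCC/C=C(/C(=O)OC(C)(C)C)Br | intermediate
10 | vinylboronic acid pinacol ester (2-ethenyl-4,4,5,5-tetramethyl-1,3,2-dioxaborolane) | C=CB1OC(C)(C)C(C)(C)O1 | starting material
11 | 4-(tert-butyldimethylsilyloxy)-2,2-dimethylbutyllithium | [Li]CC(C)(C)CCO[Si](C)(C)C(C)(C)C | intermediate
12 | lithium [4-(tert-butyldimethylsilyloxy)-2,2-dimethylbutyl](ethenyl)(pinacolato)borate | [Li+].C=C[B-]1(CC(C)(C)CCO[Si](C)(C)C(C)(C)C)OC(C)(C)C(C)(C)O1 | intermediate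
13 | tert-butyl (2E)-2-[(2S)-6-(tert-butyldimethylsilyloxy)-4,4-dimethyl-2-(4,4,5,5-tetramethyl-1,3,2-dioxaborolan-2-yl)hexyl]-7-(trimethylsilyl)hept-2-en-6-ynoate | CC(C)(C)[Si](C)(C)OCCC(C)(C)C[C@H](B1OC(C)(C)C(C)(C)O1)C/C(C(=O)OC(C)(C)C)=C\CCC#C[Si](C)(C)C | intermediate
14 | tert-butyl (2E)-2-[(2S)-6-(tert-butyldimethylsilyloxy)-2-hydroxy-4,4-dimethylhexyl]-7-(trimethylsilyl)hept-2-en-6-ynoate | CC(C)(C)[Si](C)(C)OCCC(C)(C)C[C@H](O)C/C(C(=O)OC(C)(C)C)=C\CCC#C[Si](C)(C)C | intermediate
15 | 3-methylbutanoyl chloride (isovaleryl chloride) | CC(C)CC(=O)Cl | starting material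
16 | tert-butyl (2E)-2-[(2S)-6-(tert-butyldimethylsilyloxy)-4,4-dimethyl-2-(3-methylbutanoyloxy)hexyl]-7-(trimethylsilyl)hept-2-en-6-ynoate | CC(C)(C)[Si](C)(C)OCCC(C)(C)C[C@H](OC(=O)CC(C)C)C/C(C(=O)OC(C)(C)C)=C\CCC#C[Si](C)(C)C | intermediate
17 | tert-butyl (2E)-2-[(2S)-6-hydroxy-4,4-dimethyl-2-(3-methylbutanoyloxy)hexyl]hept-2-en-6-ynoate | OCCC(C)(C)C[C@H](OC(=O)CC(C)C)C/C(C(=O)OC(C)(C)C)=C\CCC#C | intermediate
18 | tert-butyl (2E)-2-[(2S)-4,4-dimethyl-2-(3-methylbutanoyloxy)-6-oxohexyl]hept-2-en-6-ynoate | O=CCC(C)(C)C[C@H](OC(=O)CC(C)C)C/C(C(=O)OC(C)(C)C)=C\CCC#C | intermediate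
19 | tert-butyl (1E,6S,10S)-8,8-dimethyl-5-methylidene-10-(3-methylbutanoyloxy)-6-(triethylsilyloxy)cycloundec-1-ene-1-carboxylate | C=C1CC/C=C(/C(=O)OC(C)(C)C)C[C@@H](OC(=O)CC(C)C)CC(C)(C)C[C@@H]1O[Si](CC)(CC)CC | intermediate
20 | trimethylsilyl (1E,6S,10S)-8,8-dimethyl-5-methylidene-10-(3-methylbutanoyloxy)-6-(triethylsilyloxy)cycloundec-1-ene-1-carboxylate | C=C1CC/C=C(/C(=O)O[Si](C)(C)C)C[C@@H](OC(=O)CC(C)C)CC(C)(C)C[C@@H]1O[Si](CC)(CC)CC | intermediate
21 | (1E,6S,10S)-6-hydroxy-8,8-dimethyl-5-methylidene-10-(3-methylbutanoyloxy)cycloundec-1-ene-1-carboxylic acid (CNP0400752.1) | C=C1CC/C=C(/C(=O)O)C[C@@H](OC(=O)CC(C)C)CC(C)(C)C[C@@H]1O | target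

## Step count and uncertain steps

Total: 12 steps. Longest linear sequence: 10 steps (steps 1–3 and 6–12 from 1); the second branch adds steps 4 and 5.

**Step 6 (key step).**
- Most likely failure: halide inhibition of the alkene-binding event. Bromide from 9 and iodide from the exchange compete with the vinyl group of 12 for the cationic palladium centre, which stalls the catalyst or diverts it to direct transfer of the vinyl or alkyl group. Lesser risks are β-hydride elimination from the C6–Pd intermediate, lower enantioselection with the β-branched migrating group, and insertion of the tethered silylalkyne into the alkenyl–palladium bond.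
- Fallback: the two bonds are made in separate known steps. Setting out from 4, alkyllithium 11 is transmetalated with ZnCl2 and coupled with vinyl bromide under Pd(PPh3)4 (Negishi coupling; the zinc reagent has no β-hydrogen) to give the terminal alkene tert-butyl[(3,3-dimethylhex-5-en-1-yl)oxy]dimethylsilane F1. Enantioselective diboration of F1 with B2pin2 under Pt(dba)3 and a TADDOL-derived phosphonite gives 2,2'-[(2R)-6-(tert-butyldimethylsilyloxy)-4,4-dimethylhexane-1,2-diyl]bis(4,4,5,5-tetramethyl-1,3,2-dioxaborolane) F2. Suzuki–Miyaura coupling of the primary boronate of F2 with 9 (Pd(OAc)2, RuPhos, KOH, THF/H2O) comes back to the route at 13.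

**Step 11.**
- Most likely failure: poor facial selectivity at C11, since nothing in the open chain enforces one face of the aldehyde. Some closure at the terminal alkyne carbon (twelve-membered endocyclic isomer) and oligomerisation are further risks; a bulkier silane and slower addition answer those within the step.
- Fallback: C11 is set by a reagent instead. Setting out from 19 (with whatever share of its C11 epimer is formed), PPTS in MeOH gives the epimeric alcohols tert-butyl (1E,10S)-6-hydroxy-8,8-dimethyl-5-methylidene-10-(3-methylbutanoyloxy)cycloundec-1-ene-1-carboxylate F3. Dess–Martin oxidation gives the enone tert-butyl (1E,10S)-8,8-dimethyl-5-methylidene-10-(3-methylbutanoyloxy)-6-oxocycloundec-1-ene-1-carboxylate F4. Corey–Bakshi–Shibata reduction with catecholborane and (R)-2-methyl-CBS-oxazaborolidine, in which the 2-substituted alkenyl flank acts as the large group, should give the 11S alcohol tert-butyl (1E,6S,10S)-6-hydroxy-8,8-dimethyl-5-methylidene-10-(3-methylbutanoyloxy)cycloundec-1-ene-1-carboxylate F5. F5 is taken through the conditions of step 12 and comes back at 21.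

**Step 5.**
- Most likely failure: incomplete geometric control in the Wittig step, with an E isomer that is hard to remove, and contamination by unbrominated enoate if halogenation of the ylide is incomplete.
- Fallback: tert-butyl 2,2,2-tribromoacetate F6 is prepared from tribromoacetic acid and tert-butyl 2,2,2-trichloroacetimidate. Setting out from 6, condensation with F6 under CrCl2 in THF (Reformatsky-type addition, then anti elimination of the chromium alkoxide) gives the Z bromo enoate and comes back at 9.

**Step 12.**
- Most likely failure: ionisation of the allylic C11–O bond or migration of the exocyclic alkene under the Lewis acid, or sluggish cleavage of the hindered conjugated tert-butyl ester that tempts harsher treatment.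
- Fallback: the ester is exchanged before the sensitive allylic system exists, so the last step becomes a fluoride treatment. Setting out from 17, TMSOTf and 2,6-lutidine followed by aqueous work-up give (2E)-2-[(2S)-6-hydroxy-4,4-dimethyl-2-(3-methylbutanoyloxy)hexyl]hept-2-en-6-ynoic acid F7. Heating with 2-(trimethylsilyl)ethyl 2,2,2-trichloroacetimidate in toluene esterifies the acid alone, giving 2-(trimethylsilyl)ethyl (2E)-2-[(2S)-6-hydroxy-4,4-dimethyl-2-(3-methylbutanoyloxy)hexyl]hept-2-en-6-ynoate F8. Dess–Martin oxidation gives 2-(trimethylsilyl)ethyl (2E)-2-[(2S)-4,4-dimethyl-2-(3-methylbutanoyloxy)-6-oxohexyl]hept-2-en-6-ynoate F9. The conditions of step 11 give 2-(trimethylsilyl)ethyl (1E,6S,10S)-8,8-dimethyl-5-methylidene-10-(3-methylbutanoyloxy)-6-(triethylsilyloxy)cycloundec-1-ene-1-carboxylate F10. TBAF in THF then removes both silicon-based groups and comes back at 21.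

## Further compounds

F1 | step 6 | tert-butyl[(3,3-dimethylhex-5-en-1-yl)oxy]dimethylsilane | C=CCC(C)(C)CCO[Si](C)(C)C(C)(C)C
F2 | step 6 | 2,2'-[(2R)-6-(tert-butyldimethylsilyloxy)-4,4-dimethylhexane-1,2-diyl]bis(4,4,5,5-tetramethyl-1,3,2-dioxaborolane) | CC(C)(C)[Si](C)(C)OCCC(C)(C)C[C@H](B1OC(C)(C)C(C)(C)O1)CB1OC(C)(C)C(C)(C)O1
F3 | step 11 | tert-butyl (1E,10S)-6-hydroxy-8,8-dimethyl-5-methylidene-10-(3-methylbutanoyloxy)cycloundec-1-ene-1-carboxylate, mixture of epimers at ring position 6 (C11) | C=C1CC/C=C(/C(=O)OC(C)(C)C)C[C@@H](OC(=O)CC(C)C)CC(C)(C)CC1O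
F4 | step 11 | tert-butyl (1E,10S)-8,8-dimethyl-5-methylidene-10-(3-methylbutanoyloxy)-6-oxocycloundec-1-ene-1-carboxylate | C=C1CC/C=C(/C(=O)OC(C)(C)C)C[C@@H](OC(=O)CC(C)C)CC(C)(C)CC1=O
F5 | step 11 | tert-butyl (1E,6S,10S)-6-hydroxy-8,8-dimethyl-5-methylidene-10-(3-methylbutanoyloxy)cycloundec-1-ene-1-carboxylate | C=C1CC/C=C(/C(=O)OC(C)(C)C)C[C@@H](OC(=O)CC(C)C)CC(C)(C)C[C@@H]1O
F6 | step 5 | tert-butyl 2,2,2-tribromoacetate | CC(C)(C)OC(=O)C(Br)(Br)Br
F7 | step 12 | (2E)-2-[(2S)-6-hydroxy-4,4-dimethyl-2-(3-methylbutanoyloxy)hexyl]hept-2-en-6-ynoic acid | OCCC(C)(C)C[C@H](OC(=O)CC(C)C)C/C(C(=O)O)=C\CCC#C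
F8 | step 12 | 2-(trimethylsilyl)ethyl (2E)-2-[(2S)-6-hydroxy-4,4-dimethyl-2-(3-methylbutanoyloxy)hexyl]hept-2-en-6-ynoate | OCCC(C)(C)C[C@H](OC(=O)CC(C)C)C/C(C(=O)OCC[Si](C)(C)C)=C\CCC#C
F9 | step 12 | 2-(trimethylsilyl)ethyl (2E)-2-[(2S)-4,4-dimethyl-2-(3-methylbutanoyloxy)-6-oxohexyl]hept-2-en-6-ynoate | O=CCC(C)(C)C[C@H](OC(=O)CC(C)C)C/C(C(=O)OCC[Si](C)(C)C)=C\CCC#C
F10 | step 12 | 2-(trimethylsilyl)ethyl (1E,6S,10S)-8,8-dimethyl-5-methylidene-10-(3-methylbutanoyloxy)-6-(triethylsilyloxy)cycloundec-1-ene-1-carboxylate | C=C1CC/C=C(/C(=O)OCC[Si](C)(C)C)C[C@@H](OC(=O)CC(C)C)CC(C)(C)C[C@@H]1O[Si](CC)(CC)CC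
A1 | alternative 1 | 7-(tert-butyldimethylsilyloxy)-9,9-dimethylcycloundec-4-yn-11-one (target numbering) | O=C1CCCC#CC[C@@H](O[Si](C)(C)C(C)(C)C)CC(C)(C)C1
A2 | alternative 1 | 8-(tert-butyldimethylsilyloxy)-4a,9a-epoxy-6,6-dimethyldecahydro-1H-benzo[7]annulen-1-one (six–seven fused epoxy ketone; epoxide configuration immaterial) | O=C1CCCC23OC12C[C@@H](O[Si](C)(C)C(C)(C)C)CC(C)(C)C3
A3 | alternative 2 | tert-butyl (1E,6S,10S)-6-(tert-butyldimethylsilyloxy)-8,8-dimethyl-5-methylidene-10-(3-methylbutanoyloxy)cycloundec-1-ene-1-carboxylate (protected target) | C=C1CC/C=C(/C(=O)OC(C)(C)C)C[C@@H](OC(=O)CC(C)C)CC(C)(C)C[C@@H]1O[Si](C)(C)C(C)(C)C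
A4 | alternative 2 | open-chain N-hydroxyphthalimide ester of the acid attached to C3, with C4 as (E)-β-phenylsulfonyl tert-butyl enoate, C7 isovalerate, C11 tert-butyldimethylsilyl ether and C1 methylidene | O=C(ON1C(=O)c2ccccc2C1=O)CCC(=C)[C@@H](O[Si](C)(C)C(C)(C)C)CC(C)(C)C[C@H](OC(=O)CC(C)C)C/C(C(=O)OC(C)(C)C)=C\S(=O)(=O)c1ccccc1
A5 | alternative 3 | tert-butyl 7-(tert-butyldimethylsilyloxy)-9,9-dimethyl-11-oxocycloundec-4-ene-5-carboxylate (target numbering) | O=C1CCC/C=C(/C(=O)OC(C)(C)C)C[C@@H](O[Si](C)(C)C(C)(C)C)CC(C)(C)C1
A6 | alternative 3 | tert-butyl 6-(tert-butyldimethylsilyloxy)-1,2-diethenyl-2-hydroxy-4,4-dimethylcycloheptane-1-carboxylate (vinyl groups cis) | C=C[C@]1(O)CC(C)(C)C[C@H](O[Si](C)(C)C(C)(C)C)C[C@@]1(C=C)C(=O)OC(C)(C)C
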